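**Plan**

1. Retrosynthetic cuts: the O4–acyl bond, then the two carbonate C–O bonds of a temporary O4/O8a bridge. Next, in one operation, C3–C3a of the five-membered ring together with O–C4, which leads back to a monocyclic cycloheptadienyl tert-butyl carbonate. Then C8a–C1 (propargylation of a dienone). The seven-membered ring goes back to 4-methylanisole by a one-carbon ring expansion.
2. Forward order: the seven-membered ring is made first (Birch diene, chloro(methyl)carbene, ring expansion to 2,5-dimethylcyclohepta-2,4-dienone). The C1–C2–C3 alkyne arm is then put on C8a. One gold-catalysed cascade closes the cyclopentene and a cyclic carbonate. C2=C3 saturation, carbonate hydrolysis and 4-methoxybenzoylation finish the route.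
3. Enabling feature: C3a is the terminus of the conjugated diene C3a=C4–C5=C6 in the seven-membered ring and the neighbour of the carbinol carbon C8a. When C3a attacks a gold-bound alkyne carbon C3 that hangs on C8a, the charge goes to the allyl unit C4–C6. O8a stands 1,3 to C4 and can deliver a carbonate oxygen to it, and the surviving C5=C6 bond is the trisubstituted alkene of the target.
4. Stereochemistry: C1 comes from (R)-4-methylpent-1-yn-3-ol by chirality transfer through an allenylzinc. C8a comes from the closed transition state of that addition. C3a comes from the cis fusion enforced by the C8a–C1–C2–C3 tether. C4 comes from intramolecular delivery of the carbonate oxygen, anti to the new C–C bond.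
5. Atom numbers are those of the azulene skeleton of the target: C1 (CH–isopropyl), C2, C3, C3a (C–methyl), C4 (CH–O), C5=C6 (methyl on C6), C7, C8, C8a (C–OH).

Key step: step 7

Assumption: (R)-4-methylpent-1-yn-3-ol is taken as a purchasable enantiopure alcohol (the racemate is a catalogue compound).

**Route**

Step 1
Reactants: 1 4-methylanisole
Product: 2 1-methoxy-4-methylcyclohexa-1,4-diene
Conditions: Li, NH3 (l), THF, t-BuOH, −78 to −33 °C; then solid NH4Cl
Reagents that add atoms: none
Why: Birch reduction of an anisole should stop at the unconjugated 2,5-dihydro stage with the methoxy group on a double bond, which supplies the enol ether needed for ring expansion; no stereocenter is formed.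

Step 2
Reactants: 2 1-methoxy-4-methylcyclohexa-1,4-diene
Product: 3 7-chloro-1-methoxy-4,7-dimethylbicyclo[4.1.0]hept-3-ene (racemic; both C7 epimers)
Conditions: CH3CHCl2, n-BuLi, Et2O, −40 °C to rt
Reagents that add atoms: 1,1-dichloroethane, CC(Cl)Cl
Why: Halocarbene cyclopropanation: the lithium carbenoid of chloro(methyl)carbene is electrophilic and should add to the enol ether C=C in preference to the trisubstituted alkyl alkene; the stereocenters formed are all destroyed in step 3.

Step 3
Reactants: 3 7-chloro-1-methoxy-4,7-dimethylbicyclo[4.1.0]hept-3-ene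
Product: 5 2,5-dimethylcyclohepta-2,4-dien-1-one, via 2,5-dimethylcyclohepta-2,5-dien-1-one 4 (not isolated)
Conditions: Et3N, dioxane/H2O (4:1), 90 °C; then DBU (0.2 equiv), CH2Cl2, rt
Reagents that add atoms: water, O
Why: Cyclopropyl-to-allyl cation ring expansion: loss of chloride with opening of the cyclopropane bond that carries the methoxy group gives the 2-methylcycloheptenone oxocarbenium ion, water releases ketone 4, and base should move the isolated C=C bond into the linearly conjugated dienone; no stereocenter.

Step 4
Reactants: 6 (R)-4-methylpent-1-yn-3-ol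
Product: 7 (R)-4-methylpent-1-yn-3-yl methanesulfonate
Conditions: MsCl, Et3N, CH2Cl2, −78 to 0 °C
Reagents that add atoms: methanesulfonyl chloride, CS(=O)(=O)Cl
Why: Sulfonylation at oxygen does not break the C–O bond, so the R configuration is retained.

Step 5
Reactants: 5 2,5-dimethylcyclohepta-2,4-dien-1-one; 7 (R)-4-methylpent-1-yn-3-yl methanesulfonate (1.5 equiv)
Product: 9 (1S)-2,5-dimethyl-1-[(3S)-4-methylpent-1-yn-3-yl]cyclohepta-2,4-dien-1-ol, via allenylzinc reagent 8 (not isolated)
Conditions: Pd(OAc)2 (5 mol %), PPh3 (5 mol %), Et2Zn (3 equiv), THF, −20 to 0 °C; aq NH4Cl/NH3 (pH 8)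
Reagents that add atoms: none
Why: Chirality-transfer propargylation: zerovalent palladium ionises the mesylate by anti SN2' attack, Et2Zn converts the allenylpalladium into the configurationally defined allenylzinc 8, and 8 should add to the ketone through a closed SE2' transition state, so that the propargylic carbon is set with net inversion from 7 (3S) and the carbinol carbon (1S) by the arrangement that keeps the isopropyl group anti to the bulkier C(CH3)=C arm of the ring (anti adduct).

Step 6
Reactants: 9 (1S)-2,5-dimethyl-1-[(3S)-4-methylpent-1-yn-3-yl]cyclohepta-2,4-dien-1-ol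
Product: 10 tert-butyl (1S)-2,5-dimethyl-1-[(3S)-4-methylpent-1-yn-3-yl]cyclohepta-2,4-dien-1-yl carbonate
Conditions: LiN(SiMe3)2, THF, −78 °C; then Boc2O, −78 to 0 °C
Reagents that add atoms: di-tert-butyl dicarbonate, CC(C)(C)OC(=O)OC(=O)OC(C)(C)C
Why: O-Acylation of the lithium alkoxide of the tertiary alcohol installs the carbonate that serves as the internal oxygen nucleophile; no stereocenter is touched.

Step 7
Reactants: 10 tert-butyl (1S)-2,5-dimethyl-1-[(3S)-4-methylpent-1-yn-3-yl]cyclohepta-2,4-dien-1-yl carbonate
Product: 11 cyclic carbonate (1,3-dioxan-2-one bridging O4 and O8a) of (1S,3aR,4S,8aS)-3a,6-dimethyl-1-(propan-2-yl)-3a,4,7,8-tetrahydroazulene-4,8a(1H)-diol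
Conditions: (Ph3P)AuNTf2 (5 mol %), CH2Cl2, −20 °C to rt
Reagents that add atoms: none
Why: Proposed new method: cationic monovalent gold binds the terminal alkyne of 10, the C3a terminus of the C3a=C4–C5=C6 diene attacks the alkyne carbon C3 anti to gold in a 5-endo-dig closure of the cyclopentene, the charge spreads over C4–C6 as an allyl cation, the carbonyl oxygen of the C8a carbonate closes a 1,3-dioxan-2-one on C4 in a 6-exo-trig closure, and the tert-butyl group leaves as 2-methylpropene, the proton of which cleaves the C2–Au bond. The closest known reaction types are the carbonate-terminated gold cyclisation of 3-(tert-butoxycarbonyloxy)-1,5-enynes and the 5-endo hydroxycyclisation of 1,5-enynes, and what has not been shown is a diene terminus as the nucleophile with capture of the cation 1,3 instead of 1,2 to the carbonate-bearing carbon. The new stereocenter C3a is controlled by the tether C8a–C1–C2–C3, which can reach only the ring face that carries C1, so the five-membered ring should be cis-fused and the C3a methyl group should end cis to O8a. The new stereocenter C4 is controlled by the carbonate, which is held on the O8a face and adds anti to the new C3–C3a bond, so that O4, O8a and the C3a methyl group should all be cis. The step needs C–C bond formation at C3a and not at C4 and oxygen capture at C4 and not at C6: the first is secured by the allyl stabilisation that only attack through C3a provides and by the strain of the bridged bicyclo[4.3.1] ring that attack through C4 would give, the second by the carbonate tether, which is too short to reach C6. C1 and C8a pass through unchanged.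

Step 8
Reactants: 11 cyclic carbonate of (1S,3aR,4S,8aS)-3a,6-dimethyl-1-(propan-2-yl)-3a,4,7,8-tetrahydroazulene-4,8a(1H)-diol
Product: 12 cyclic carbonate of (1R,3aR,4S,8aS)-3a,6-dimethyl-1-(propan-2-yl)-2,3,3a,4,7,8-hexahydroazulene-4,8a(1H)-diol
Conditions: 2-nitrobenzenesulfonyl hydrazide, Et3N, CH2Cl2, rt
Reagents that add atoms: none
Why: Diimide reduction: concerted syn transfer of H2 should go to the strained cis-disubstituted cyclopentene far faster than to the trisubstituted C5=C6 bond and cannot cleave the allylic carbonate; no new stereocenter (the C1 descriptor changes from S to R only because C2 loses priority).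

Step 9
Reactants: 12 cyclic carbonate of (1R,3aR,4S,8aS)-3a,6-dimethyl-1-(propan-2-yl)-2,3,3a,4,7,8-hexahydroazulene-4,8a(1H)-diol
Product: 13 (1R,3aR,4S,8aS)-3a,6-dimethyl-1-(propan-2-yl)-2,3,3a,4,7,8-hexahydroazulene-4,8a(1H)-diol
Conditions: LiOH, THF/H2O (3:1), 40 °C
Reagents that add atoms: none
Why: Saponification of the cyclic carbonate by attack of hydroxide at the carbonyl carbon leaves both C–O bonds, and so both carbinol configurations, intact.

Step 10
Reactants: 13 (1R,3aR,4S,8aS)-3a,6-dimethyl-1-(propan-2-yl)-2,3,3a,4,7,8-hexahydroazulene-4,8a(1H)-diol; 14 4-methoxybenzoyl chloride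
Product: 15 (1R,3aR,4S,8aS)-8a-hydroxy-3a,6-dimethyl-1-(propan-2-yl)-1,2,3,3a,4,7,8,8a-octahydroazulen-4-yl 4-methoxybenzoate
Conditions: pyridine, DMAP (0.1 equiv), CH2Cl2, 0 °C to rt
Reagents that add atoms: none
Why: Nucleophile-catalysed acylation (DMAP) should take place at the secondary allylic C4 hydroxyl only, because the tertiary ring-fusion hydroxyl is too hindered; C4 keeps its configuration since its C–O bond is not broken.

**Compound list**

1 | 4-methylanisole | COc1ccc(C)cc1 | starting material
2 | 1-methoxy-4-methylcyclohexa-1,4-diene | COC1=CCC(C)=CC1 | intermediate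
3 | 7-chloro-1-methoxy-4,7-dimethylbicyclo[4.1.0]hept-3-ene (racemic; both C7 epimers) | COC12CC=C(C)CC1C2(C)Cl | intermediate
4 | 2,5-dimethylcyclohepta-2,5-dien-1-one | O=C1C(C)=CCC(C)=CC1 | intermediate (not isolated)
5 | 2,5-dimethylcyclohepta-2,4-dien-1-one | O=C1C(C)=CC=C(C)CC1 | intermediate
6 | (R)-4-methylpent-1-yn-3-ol | C#C[C@H](O)C(C)C | starting material
7 | (R)-4-methylpent-1-yn-3-yl methanesulfonate | C#C[C@H](OS(C)(=O)=O)C(C)C | intermediate
8 | ethyl[(aS)-4-methylpenta-1,2-dien-1-yl]zinc | CC[Zn]C([H])=[C@@]=C([H])C(C)C | intermediate (not isolated)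
9 | (1S)-2,5-dimethyl-1-[(3S)-4-methylpent-1-yn-3-yl]cyclohepta-2,4-dien-1-ol | C#C[C@H](C(C)C)[C@@]1(O)CCC(C)=CC=C1C | intermediate
10 | tert-butyl (1S)-2,5-dimethyl-1-[(3S)-4-methylpent-1-yn-3-yl]cyclohepta-2,4-dien-1-yl carbonate | C#C[C@H](C(C)C)[C@@]1(OC(=O)OC(C)(C)C)CCC(C)=CC=C1C | intermediate
11 | cyclic carbonate of (1S,3aR,4S,8aS)-3a,6-dimethyl-1-(propan-2-yl)-3a,4,7,8-tetrahydroazulene-4,8a(1H)-diol | O=C1O[C@H]2C=C(C)CC[C@]3(O1)[C@@H](C(C)C)C=C[C@]23C | intermediate
12 | cyclic carbonate of (1R,3aR,4S,8aS)-3a,6-dimethyl-1-(propan-2-yl)-2,3,3a,4,7,8-hexahydroazulene-4,8a(1H)-diol | O=C1O[C@H]2C=C(C)CC[C@]3(O1)[C@@H](C(C)C)CC[C@]23C | intermediate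
13 | (1R,3aR,4S,8aS)-3a,6-dimethyl-1-(propan-2-yl)-2,3,3a,4,7,8-hexahydroazulene-4,8a(1H)-diol | O[C@H]1C=C(C)CC[C@]2(O)[C@@H](C(C)C)CC[C@]12C | intermediate
14 | 4-methoxybenzoyl chloride | COc1ccc(C(Cl)=O)cc1 | starting material
15 | (1R,3aR,4S,8aS)-8a-hydroxy-3a,6-dimethyl-1-(propan-2-yl)-1,2,3,3a,4,7,8,8a-octahydroazulen-4-yl 4-methoxybenzoate | COc1ccc(C(=O)O[C@H]2C=C(C)CC[C@]3(O)[C@@H](C(C)C)CC[C@]23C)cc1 | target

**Step count and risks**

Total step count: 10. Longest linear sequence: 9 steps (steps 1 to 3 and 5 to 10, from 4-methylanisole); the mesylate branch is one step.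

Steps most likely to fail:

1. Step 7 (the step beyond known chemistry). What may go wrong is diversion of the substrate before the C–C bond forms. The carbonate carbonyl may attack the gold-bound alkyne, or the tertiary dienylic C8a–O bond may ionise, in place of attack by the diene terminus.
 The fallback sets out from 9 and comes back at 13, and it uses known reaction types only. 9 is silylated (Et3SiOTf, 2,6-lutidine) to the triethylsilyl ether F1. The 5-endo hydroxycyclisation of 1,5-enynes ((Ph3P)AuNTf2, wet dioxane) then closes C3–C3a with water as external nucleophile and should give a mixture of the C4 alcohol F2 and the C6 alcohol F3. [C5H5NH][CrO3Cl] converges both on the enone F4, by direct oxidation of F2 and by oxidative 1,3-transposition of F3. Luche reduction (NaBH4, CeCl3) from the face opposite the angular methyl group should give the 4S alcohol F5. Diimide saturates C2=C3 to give the saturated silyl ether F6, and Bu4NF removes the silyl group to give 13.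

2. Step 5. What may go wrong is slow addition to the conjugated, α-branched ketone, which would let the allenylzinc lose its axial configuration or add with poor anti selectivity.
 The fallback sets out from 6 (with 5) and comes back at 9. 6 is converted with methyl chloroformate and pyridine into the methyl carbonate F7. Copper-catalysed anti SN2' borylation (CuOtBu, Xantphos, B2pin2) gives the configurationally stable allenylboronate F8. F8 is heated with 5 in the presence of 2,2'-biphenol (diol-exchange activation) and should add through the same closed transition state. Oxidative work-up (NaBO3) gives 9.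

3. Step 8. What may go wrong is incomplete reduction of the cyclopentene, which is flanked by C1 and the quaternary C3a, or reduction of C5=C6 when the reagent is forced.
 The fallback sets out from 11 and comes back at 15. 11 is saponified (LiOH) to the cyclopentene diol F9, which is acylated at O4 with 14 (pyridine, DMAP) to the cyclopentene ester F10. The free C8a hydroxyl then directs [Ir(cod)(PCy3)(py)]PF6/H2 to the homoallylic C2=C3 bond, while C5=C6 has no free allylic hydroxyl left; this gives 15.

**Further compounds**

F1 | step 7 | triethyl{[(1S)-2,5-dimethyl-1-[(3S)-4-methylpent-1-yn-3-yl]cyclohepta-2,4-dien-1-yl]oxy}silane | C#C[C@H](C(C)C)[C@@]1(O[Si](CC)(CC)CC)CCC(C)=CC=C1C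
F2 | step 7 | (1S,3aR,8aS)-3a,6-dimethyl-1-(propan-2-yl)-8a-[(triethylsilyl)oxy]-1,3a,4,7,8,8a-hexahydroazulen-4-ol (C4 epimers) | OC1C=C(C)CC[C@]2(O[Si](CC)(CC)CC)[C@@H](C(C)C)C=C[C@]12C
F3 | step 7 | (1S,3aR,8aS)-3a,6-dimethyl-1-(propan-2-yl)-8a-[(triethylsilyl)oxy]-1,3a,6,7,8,8a-hexahydroazulen-6-ol (C6 epimers) | C1=CC(C)(O)CC[C@]2(O[Si](CC)(CC)CC)[C@@H](C(C)C)C=C[C@]12C
F4 | step 7 | (1S,3aS,8aS)-3a,6-dimethyl-1-(propan-2-yl)-8a-[(triethylsilyl)oxy]-3a,7,8,8a-tetrahydroazulen-4(1H)-one | O=C1C=C(C)CC[C@]2(O[Si](CC)(CC)CC)[C@@H](C(C)C)C=C[C@]12C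
F5 | step 7 | (1S,3aR,4S,8aS)-3a,6-dimethyl-1-(propan-2-yl)-8a-[(triethylsilyl)oxy]-1,3a,4,7,8,8a-hexahydroazulen-4-ol | O[C@H]1C=C(C)CC[C@]2(O[Si](CC)(CC)CC)[C@@H](C(C)C)C=C[C@]12C
F6 | step 7 | (1R,3aR,4S,8aS)-3a,6-dimethyl-1-(propan-2-yl)-8a-[(triethylsilyl)oxy]-1,2,3,3a,4,7,8,8a-octahydroazulen-4-ol | O[C@H]1C=C(C)CC[C@]2(O[Si](CC)(CC)CC)[C@@H](C(C)C)CC[C@]12C
F7 | step 5 | methyl (R)-4-methylpent-1-yn-3-yl carbonate | C#C[C@H](OC(=O)OC)C(C)C
F8 | step 5 | 4,4,5,5-tetramethyl-2-[(aS)-4-methylpenta-1,2-dien-1-yl]-1,3,2-dioxaborolane | CC1(C)OB(OC1(C)C)C([H])=[C@@]=C([H])C(C)C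
F9 | step 8 | (1S,3aR,4S,8aS)-3a,6-dimethyl-1-(propan-2-yl)-3a,4,7,8-tetrahydroazulene-4,8a(1H)-diol | O[C@H]1C=C(C)CC[C@]2(O)[C@@H](C(C)C)C=C[C@]12C
F10 | step 8 | (1S,3aR,4S,8aS)-8a-hydroxy-3a,6-dimethyl-1-(propan-2-yl)-1,3a,4,7,8,8a-hexahydroazulen-4-yl 4-methoxybenzoate | COc1ccc(C(=O)O[C@H]2C=C(C)CC[C@]3(O)[C@@H](C(C)C)C=C[C@]23C)cc1
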